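**Plan**
1. Cuts: the two phenolic C–O bonds (C2–O, C3–O) go back to C–B bonds and these to the C2≡C3 triple bond of a benzyne; then the ester O–C1' bond, then C16'–C17' of the chain, last the aryl–CO2H and aryl–Si bonds of the arene piece.
2. Enabling feature: the hydroxyls sit on the adjacent ring carbons C2 and C3, next to the ester-bearing C1. These are the two carbons of the triple bond of a 3-(alkoxycarbonyl)benzyne, and because the two groups are identical a symmetric B–B reagent can add with no regiochemical question.
3. Forward: no ring is built (the benzene ring is bought). Arene acid 9 comes from 2,6-dibromophenol (steps 1–3), alcohol 15 from a C5 Grignard reagent and a C16 bromide (steps 4–6); then esterification, triflation, aryne diboration and oxidation (steps 7–10).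
4. Stereochemistry: the only stereocentre (C18', S) is bought in (S)-1-bromo-2-methylbutane and is never a reacting centre; the descriptor stays S because the new long chain outranks ethyl just as CH2Br did.

Key step: step 9

Remark: ring numbering is C1 (ester), C2 and C3 (oxygen-bearing carbons); primed numbers count the alkyl chain from the ester oxygen.

**Step 1**
Reactants: 1 2,6-dibromophenol
Product: 2 (2,6-dibromophenoxy)trimethylsilane
Conditions: HMDS, neat, 80 °C; volatiles removed in vacuo
Reagents that add atoms: hexamethyldisilazane (HMDS), C[Si](C)(C)N[Si](C)(C)C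
Why: O-Silylation of the acidic phenol with HMDS, driven by loss of ammonia, places on oxygen the trimethylsilyl group that step 2 moves to carbon.

**Step 2**
Reactants: 2 (2,6-dibromophenoxy)trimethylsilane
Product: 5 2-bromo-6-(trimethylsilyl)phenol, via (2-bromo-6-lithiophenoxy)trimethylsilane 3 (not isolated), via lithium 2-bromo-6-(trimethylsilyl)phenolate 4 (not isolated)
Conditions: n-BuLi (1.05 equiv), THF, −78 °C → rt; cold 1 M HCl to pH 5
Reagents that add atoms: none
Why: Bromine–lithium exchange at one of the two equivalent C–Br bonds gives aryllithium 3, whose anionic 1,3 O-to-C silyl shift (retro-Brook rearrangement) leads to phenolate 4, and this electron-rich phenolate resists a second exchange so that the remaining bromine is kept for step 3.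

**Step 3**
Reactants: 5 2-bromo-6-(trimethylsilyl)phenol
Product: 9 2-hydroxy-3-(trimethylsilyl)benzoic acid, via sodium 2-bromo-6-(trimethylsilyl)phenolate 6 (not isolated), via sodium 2-lithio-6-(trimethylsilyl)phenolate 7 (not isolated), via lithium sodium 2-oxido-3-(trimethylsilyl)benzoate 8 (not isolated)
Conditions: NaH (1.1 equiv), THF, 0 °C → rt; t-BuLi (2.1 equiv), −78 °C; CO2 (g), −78 °C → rt; cold 1 M HCl, 0 °C
Reagents that add atoms: carbon dioxide, O=C=O
Why: NaH removes the phenolic proton to give sodium phenolate 6, t-BuLi then performs bromine–lithium exchange to aryllithium 7 while its second equivalent destroys the tert-butyl bromide formed so that no alkyl halide is left to alkylate 7, and carboxylation of the aryllithium with CO2 gives salt 8, from which brief cold acidification should release the acid without protodesilylation (the hydride/alkyllithium variant of the classical dimetalation–carboxylation of ortho-bromophenols).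

**Step 4**
Reactants: 10 16-bromohexadecan-1-ol
Product: 11 [(16-bromohexadecyl)oxy](tert-butyl)dimethylsilane
Conditions: TBSCl, imidazole, CH2Cl2, rt
Reagents that add atoms: tert-butyldimethylsilyl chloride (TBSCl), CC(C)(C)[Si](C)(C)Cl
Why: Routine silyl-ether protection of the primary alcohol, needed because the next step uses a Grignard reagent.

**Step 5**
Reactants: 12 (S)-1-bromo-2-methylbutane; 11 [(16-bromohexadecyl)oxy](tert-butyl)dimethylsilane
Product: 14 tert-butyldimethyl{[(S)-18-methylicosyl]oxy}silane, via (S)-2-methylbutylmagnesium bromide 13 (not isolated)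
Conditions: 12, Mg, THF, 40 °C; then 11, Li2CuCl4 (3 mol %), THF, −10 °C → rt
Reagents that add atoms: none
Why: Copper-catalysed cross-coupling of a primary alkyl Grignard reagent with a primary alkyl bromide (Li2CuCl4 catalysis) forms the C16'–C17' bond, and the stereocentre, beta to magnesium in 13 and never a reacting centre, is carried over from 12 unchanged.

**Step 6**
Reactants: 14 tert-butyldimethyl{[(S)-18-methylicosyl]oxy}silane
Product: 15 (S)-18-methylicosan-1-ol
Conditions: CSA (cat.), MeOH/CH2Cl2, rt
Reagents that add atoms: none
Why: Acid-catalysed methanolysis cleaves the primary silyl ether under conditions that cannot touch the saturated chain or its stereocentre.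

**Step 7**
Reactants: 9 2-hydroxy-3-(trimethylsilyl)benzoic acid; 15 (S)-18-methylicosan-1-ol
Product: 16 (S)-18-methylicosyl 2-hydroxy-3-(trimethylsilyl)benzoate
Conditions: PPh3, DIAD, THF, 0 °C → rt
Reagents that add atoms: none
Why: Mitsunobu esterification, in which the carboxylate of 9 (far more acidic than its hydrogen-bonded, silyl-flanked phenol) displaces the phosphonium-activated oxygen at C1' of the primary alcohol, forms the ester O–C1' bond chemoselectively and leaves C18' untouched.

**Step 8**
Reactants: 16 (S)-18-methylicosyl 2-hydroxy-3-(trimethylsilyl)benzoate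
Product: 17 (S)-18-methylicosyl 2-(trifluoromethylsulfonyloxy)-3-(trimethylsilyl)benzoate
Conditions: Tf2O, pyridine, CH2Cl2, 0 °C → rt
Reagents that add atoms: trifluoromethanesulfonic anhydride (Tf2O), O=S(=O)(OS(=O)(=O)C(F)(F)F)C(F)(F)F
Why: O-Triflation of a phenol with Tf2O and pyridine, routine both for salicylate esters and for 2-silylphenols, completes the ortho-silylaryl triflate needed for fluoride-induced aryne formation.

**Step 9**
Reactants: 17 (S)-18-methylicosyl 2-(trifluoromethylsulfonyloxy)-3-(trimethylsilyl)benzoate; 18 bis(pinacolato)diboron
Product: 20 (S)-18-methylicosyl 2,3-bis(4,4,5,5-tetramethyl-1,3,2-dioxaborolan-2-yl)benzoate, via (S)-18-methylicosyl 2,3-didehydrobenzoate 19 (not isolated)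
Conditions: Pt(dba)2 (5 mol %), tert-octyl isocyanide (20 mol %), KF, 18-crown-6, excess 18, DME, 80 °C, slow addition of 17
Reagents that add atoms: none
Why: KF with 18-crown-6 delivers fluoride to silicon at C3 and triflate departs from C2, releasing aryne 19 with its triple bond between C2 and C3. Zerovalent platinum bearing the isocyanide adds oxidatively to the B–B bond of 18 to give a bis(boryl) complex of divalent platinum, the strained triple bond inserts into one Pt–B bond, and C–B reductive elimination forms the second C–B bond and returns zerovalent platinum. The closest known reaction is the platinum-catalysed diboration of arynes generated from 2-(trimethylsilyl)aryl triflates, the aryne counterpart of alkyne diboration. No ring is closed and no stereocentre is formed, and the S centre at C18' is remote and untouched. Since both new substituents are the same boryl group, the orientation of addition across the unsymmetrical aryne does not matter, and the only selectivity needed is capture by the Pt–B bond in preference to aryne self-reaction, which slow addition of 17 into an excess of 18 and catalyst should secure. Neither KF nor the neutral platinum intermediates should touch the ester, whose inductive pull should make the aryne a better acceptor for insertion.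

**Step 10**
Reactants: 20 (S)-18-methylicosyl 2,3-bis(4,4,5,5-tetramethyl-1,3,2-dioxaborolan-2-yl)benzoate
Product: 21 Gentiside H, (S)-18-methylicosyl 2,3-dihydroxybenzoate
Conditions: 30% aq. H2O2, NaH2PO4/Na2HPO4 buffer (pH 7), THF, 0 °C → rt, argon; Na2S2O3 quench, dilute HCl work-up
Reagents that add atoms: hydrogen peroxide, OO
Why: Peroxide oxidation of aryl boronates (addition of hydroperoxide to boron, then 1,2-shift of the aryl carbon from boron to oxygen) converts both C–B bonds into C–OH bonds at C2 and C3, and the neutral buffer spares the ester and limits air oxidation of the catechol.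

**Compound list**
1 | 2,6-dibromophenol | Oc1c(Br)cccc1Br | starting material
2 | (2,6-dibromophenoxy)trimethylsilane | C[Si](C)(C)Oc1c(Br)cccc1Br | intermediate
3 | (2-bromo-6-lithiophenoxy)trimethylsilane | [Li]c1cccc(Br)c1O[Si](C)(C)C | intermediate
4 | lithium 2-bromo-6-(trimethylsilyl)phenolate | [Li+].[O-]c1c(Br)cccc1[Si](C)(C)C | intermediate
5 | 2-bromo-6-(trimethylsilyl)phenol | Oc1c(Br)cccc1[Si](C)(C)C | intermediate
6 | sodium 2-bromo-6-(trimethylsilyl)phenolate | [Na+].[O-]c1c(Br)cccc1[Si](C)(C)C | intermediate
7 | sodium 2-lithio-6-(trimethylsilyl)phenolate | [Na+].[O-]c1c([Li])cccc1[Si](C)(C)C | intermediate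
8 | lithium sodium 2-oxido-3-(trimethylsilyl)benzoate | [Li+].[Na+].[O-]C(=O)c1cccc([Si](C)(C)C)c1[O-] | intermediate
9 | 2-hydroxy-3-(trimethylsilyl)benzoic acid | OC(=O)c1cccc([Si](C)(C)C)c1O | intermediate
10 | 16-bromohexadecan-1-ol | OCCCCCCCCCCCCCCCCBr | starting material
11 | [(16-bromohexadecyl)oxy](tert-butyl)dimethylsilane | CC(C)(C)[Si](C)(C)OCCCCCCCCCCCCCCCCBr | intermediate
12 | (S)-1-bromo-2-methylbutane | CC[C@H](C)CBr | starting material
13 | (S)-2-methylbutylmagnesium bromide | CC[C@H](C)C[Mg]Br | intermediate
14 | tert-butyldimethyl{[(S)-18-methylicosyl]oxy}silane | CC[C@H](C)CCCCCCCCCCCCCCCCCO[Si](C)(C)C(C)(C)C | intermediate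
15 | (S)-18-methylicosan-1-ol | CC[C@H](C)CCCCCCCCCCCCCCCCCO | intermediate
16 | (S)-18-methylicosyl 2-hydroxy-3-(trimethylsilyl)benzoate | CC[C@H](C)CCCCCCCCCCCCCCCCCOC(=O)c1cccc([Si](C)(C)C)c1O | intermediate
17 | (S)-18-methylicosyl 2-(trifluoromethylsulfonyloxy)-3-(trimethylsilyl)benzoate | CC[C@H](C)CCCCCCCCCCCCCCCCCOC(=O)c1cccc([Si](C)(C)C)c1OS(=O)(=O)C(F)(F)F | intermediate
18 | bis(pinacolato)diboron | CC1(C)OB(OC1(C)C)B1OC(C)(C)C(C)(C)O1 | starting material
19 | (S)-18-methylicosyl 2,3-didehydrobenzoate (aryne) | CC[C@H](C)CCCCCCCCCCCCCCCCCOC(=O)C1=CC=CC#C1 | intermediate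
20 | (S)-18-methylicosyl 2,3-bis(4,4,5,5-tetramethyl-1,3,2-dioxaborolan-2-yl)benzoate | CC[C@H](C)CCCCCCCCCCCCCCCCCOC(=O)c1cccc(B2OC(C)(C)C(C)(C)O2)c1B1OC(C)(C)C(C)(C)O1 | intermediate
21 | Gentiside H, (S)-18-methylicosyl 2,3-dihydroxybenzoate | CC[C@H](C)CCCCCCCCCCCCCCCCCOC(=O)c1cccc(O)c1O | target

**Totals**
Total step count: 10.
Longest linear sequence: 7 steps (steps 1, 2, 3, 7, 8, 9, 10; the alcohol branch through steps 4, 5, 6 is equally long).

**Steps most likely to fail**

Step 9. The ester-flanked aryne may be consumed by self-addition before platinum delivers the boryl groups. Alternatively, fluoride may cleave the crowded triflate at sulfur and return the phenol instead of releasing the aryne. The fallback abandons the aryne and brings both oxygen atoms in ready-made; it sets out from 15 and comes back at 21. An Appel reaction (CBr4, PPh3, CH2Cl2, 0 °C) should convert 15 into (S)-1-bromo-18-methylicosane F1. Alkylation of the carboxylate of commercial 2,3-dihydroxybenzoic acid with F1 (KHCO3, DMF, 60 °C) should then give 21, since bicarbonate ionises the acid but not the phenols.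

Step 3. Halogen–lithium exchange on the electron-rich sodium phenolate may stall at −78 °C. If the mixture has to be warmed to force the exchange, the aryllithium may be quenched by proton abstraction from THF, and the arylsilane may be protodesilylated during acidification. The fallback introduces the carboxyl carbon with palladium instead of lithium; it sets out from 5 and comes back at 9. Methoxycarbonylation of the aryl bromide (Pd(OAc)2, Xantphos, CO at 1 atm, Et3N, MeOH, 70 °C) should give methyl 2-hydroxy-3-(trimethylsilyl)benzoate F2. Saponification (LiOH, THF/H2O, 40 °C) followed by cold, brief acidification should then give 9.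

Step 10. Protodeboronation may occur at the crowded C2–B bond next to the ester in the aqueous medium. The electron-rich catechol may also be over-oxidised once it is freed in the presence of peroxide. The fallback separates oxidation from unmasking; it sets out from 20 and comes back at 21. Anhydrous oxygen-atom transfer from trimethylamine N-oxide (Me3NO, CH2Cl2, rt), a known peroxide-free hydroxylation of aryl boronates, should give (S)-18-methylicosyl 2,3-bis[(4,4,5,5-tetramethyl-1,3,2-dioxaborolan-2-yl)oxy]benzoate F3, in which the catechol stays masked. Hydrolysis without oxidant (THF, dilute aqueous HCl, rt) should then release 21.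

**Further compounds**
F1 | step 9 | (S)-1-bromo-18-methylicosane | CC[C@H](C)CCCCCCCCCCCCCCCCCBr
F2 | step 3 | methyl 2-hydroxy-3-(trimethylsilyl)benzoate | COC(=O)c1cccc([Si](C)(C)C)c1O
F3 | step 10 | (S)-18-methylicosyl 2,3-bis[(4,4,5,5-tetramethyl-1,3,2-dioxaborolan-2-yl)oxy]benzoate | CC[C@H](C)CCCCCCCCCCCCCCCCCOC(=O)c1cccc(OB2OC(C)(C)C(C)(C)O2)c1OB1OC(C)(C)C(C)(C)O1
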